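All five C–Br bonds are removed at once, leading back to an unbrominated bis(3,4-dioxygenated benzyl) ether. The key step is one exhaustive electrophilic bromination. It exploits the fact that every bromine sits ortho or para to a phenolic oxygen: C2′, C5′ and C6′ of the tribromo catechol ring B, and C2 and C6 of the dibromo ring A, which flank C1 and are ortho/para to O3, whereas C5–H is ortho to O4 only. The precursor 12 therefore has O3, O3′ and O4′ free and O4 alone capped as a triisopropylsilyl ether. It is assembled from two catechol-derived benzyl fragments by neutral silver-mediated etherification, and buffered fluoride finishes the synthesis.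

Key step: step 7

Remark: the target has no stereogenic element, so it is made as the achiral compound it is. In both rings C1 is the carbon bearing CH2; ring A is the dibromo ring and ring B (primed locants) the tribromo ring.

Step 1
Reactants: 1 3,4-dihydroxybenzaldehyde; 2 triisopropylsilyl chloride; 3 acetic anhydride
Product: 5 3-acetoxy-4-triisopropylsilyloxybenzaldehyde, via 3-hydroxy-4-triisopropylsilyloxybenzaldehyde 4 (not isolated)
Conditions: TIPSCl (1.0 equiv), imidazole (2.2 equiv), DMF, –20 → 0 °C; then Ac2O (2.5 equiv), pyridine, DMAP (cat.), 0 °C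
Reagents that add atoms: triisopropylsilyl chloride CC(C)[Si](Cl)(C(C)C)C(C)C; acetic anhydride CC(=O)OC(C)=O
Why: Regioselective O-silylation followed by O-acetylation in one flask: imidazole (pKaH about 7) ionises only the 4-OH, which is para to the formyl group and much the more acidic hydroxyl, so the bulky silyl chloride should be taken up at O4 as alkyl halides are under bicarbonate, and the acetate cap on O3 is set before a base-driven silyl shift from O4 to O3 can occur.

Step 2
Reactants: 5 3-acetoxy-4-triisopropylsilyloxybenzaldehyde
Product: 6 3-acetoxy-4-triisopropylsilyloxybenzyl alcohol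
Conditions: NaBH4 (0.6 equiv), THF/EtOH, –10 °C, short contact; sat. aq. NH4Cl
Reagents that add atoms: none
Why: Chemoselective borohydride reduction of the aldehyde, which at low temperature with a buffered quench is far faster than attack on the aryl acetate, so neither the ester nor the silyl ether should be disturbed.

Step 3
Reactants: 7 4-methylbenzene-1,2-diol; 3 acetic anhydride
Product: 8 4-methyl-1,2-phenylene diacetate
Conditions: Ac2O (2.5 equiv), pyridine, DMAP (cat.), CH2Cl2, 0 °C → rt
Reagents that add atoms: acetic anhydride CC(=O)OC(C)=O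
Why: Standard DMAP-catalysed O-acetylation of both phenols, which also deactivates the ring against electrophilic bromination in the next step.

Step 4
Reactants: 8 4-methyl-1,2-phenylene diacetate; 9 N-bromosuccinimide
Product: 10 4-(bromomethyl)-1,2-phenylene diacetate
Conditions: NBS (1.05 equiv), AIBN (5 mol%), PhCF3, 85 °C
Reagents that add atoms: N-bromosuccinimide O=C1CCC(=O)N1Br
Why: Wohl–Ziegler radical bromination of the benzylic methyl group; the two acetoxy groups keep the ring inert towards electrophilic bromine, so the radical chain should take only a benzylic hydrogen.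

Step 5
Reactants: 6 3-acetoxy-4-triisopropylsilyloxybenzyl alcohol; 10 4-(bromomethyl)-1,2-phenylene diacetate
Product: 11 4-{[(3-acetoxy-4-triisopropylsilyloxybenzyl)oxy]methyl}-1,2-phenylene diacetate
Conditions: Ag2O (1.5 equiv), 10 (1.3 equiv), 4 Å MS, CH2Cl2, rt, dark
Reagents that add atoms: none
Why: Silver(I) oxide-promoted Williamson-type etherification: Ag+ assists departure of the benzylic bromide while the oxide takes up the proton, so the C–O bond forms without a free alkoxide that would transfer acetyl groups or attack silicon.

Step 6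
Reactants: 11 4-{[(3-acetoxy-4-triisopropylsilyloxybenzyl)oxy]methyl}-1,2-phenylene diacetate
Product: 12 4-[(3-hydroxy-4-triisopropylsilyloxybenzyl)oxymethyl]benzene-1,2-diol
Conditions: NH4OAc (10 equiv), MeOH/H2O 4:1, rt, argon, degassed solvents
Reagents that add atoms: none
Why: Ammonium acetate-mediated methanolysis of phenolic acetates at neutral pH should remove all three aryl esters and leave the aryl silyl ether and the dibenzyl ether intact; with the phenols never ionised, neither a silyl shift from O4 to O3 nor catechol autoxidation is triggered.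

Step 7
Reactants: 12 4-[(3-hydroxy-4-triisopropylsilyloxybenzyl)oxymethyl]benzene-1,2-diol; 9 N-bromosuccinimide
Product: 13 3,4,6-tribromo-5-[(2,6-dibromo-3-hydroxy-4-triisopropylsilyloxybenzyl)oxymethyl]benzene-1,2-diol
Conditions: NBS (5.0 equiv, recrystallised, added in portions), MeCN, –20 → 0 °C, dark, argon; aq. Na2S2O4 quench
Reagents that add atoms: N-bromosuccinimide O=C1CCC(=O)N1Br
Why: Each C–Br bond forms by electrophilic aromatic substitution: electrophilic bromine from NBS adds at a carbon ortho or para to a free phenolic OH, giving an oxygen-stabilised Wheland intermediate that rearomatises by proton loss; the closest known reaction type is the exhaustive NBS or bromine bromination of phenols and 4-alkylcatechols. No ring closes and no stereocenter is formed, so neither a mode of closure nor a stereocontrol element is involved. The regiocontrol is built into 12: ring B offers C6′ (para to O3′–H), C2′ (ortho to O3′–H) and C5′ (ortho to O4′–H), and ring A offers C6 (para) and C2 (ortho) to its only free hydroxyl O3–H. C5 of ring A is meta to O3 and ortho only to the silylated O4, whose lone pair is less available and whose isopropyl groups shield that carbon, on a ring that by then carries two bromines. Exactly five equivalents added cold should keep the reagent from the two slower side paths, substitution at C5 and ipso attack at C1′ or C1 with loss of the benzylic carbon. NBS releases succinimide and not HBr, so the acid-labile para-oxygenated dibenzyl ether and the silyl ether should persist, and the reductive quench returns any ortho-quinone formed on ring B to the catechol.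

Step 8
Reactants: 13 3,4,6-tribromo-5-[(2,6-dibromo-3-hydroxy-4-triisopropylsilyloxybenzyl)oxymethyl]benzene-1,2-diol
Product: 14 3,4,6-tribromo-5-[(2,6-dibromo-3,4-dihydroxybenzyl)oxymethyl]benzene-1,2-diol
Conditions: TBAF (1.2 equiv), AcOH (1.5 equiv), THF, 0 °C; pH 5 phosphate work-up, no alcoholic solvents
Reagents that add atoms: none
Why: Fluoride-induced Si–O cleavage of the aryl silyl ether; acetic acid protonates the phenoxide as it forms, so 1,6-elimination to a quinone methide with loss of the benzylic ether and base-promoted oxidation of the bromocatechols should be avoided.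

Compound list
1 | 3,4-dihydroxybenzaldehyde | O=Cc1ccc(O)c(O)c1 | starting material
2 | triisopropylsilyl chloride | CC(C)[Si](Cl)(C(C)C)C(C)C | starting material
3 | acetic anhydride | CC(=O)OC(C)=O | starting material
4 | 3-hydroxy-4-triisopropylsilyloxybenzaldehyde | O=Cc1ccc(O[Si](C(C)C)(C(C)C)C(C)C)c(O)c1 | intermediate
5 | 3-acetoxy-4-triisopropylsilyloxybenzaldehyde | CC(=O)Oc1cc(C=O)ccc1O[Si](C(C)C)(C(C)C)C(C)C | intermediate
6 | 3-acetoxy-4-triisopropylsilyloxybenzyl alcohol | CC(=O)Oc1cc(CO)ccc1O[Si](C(C)C)(C(C)C)C(C)C | intermediate
7 | 4-methylbenzene-1,2-diol | Cc1ccc(O)c(O)c1 | starting material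
8 | 4-methyl-1,2-phenylene diacetate | CC(=O)Oc1ccc(C)cc1OC(C)=O | intermediate
9 | N-bromosuccinimide | O=C1CCC(=O)N1Br | starting material
10 | 4-(bromomethyl)-1,2-phenylene diacetate | CC(=O)Oc1ccc(CBr)cc1OC(C)=O | intermediate
11 | 4-{[(3-acetoxy-4-triisopropylsilyloxybenzyl)oxy]methyl}-1,2-phenylene diacetate | CC(=O)Oc1cc(COCc2ccc(OC(C)=O)c(OC(C)=O)c2)ccc1O[Si](C(C)C)(C(C)C)C(C)C | intermediate
12 | 4-[(3-hydroxy-4-triisopropylsilyloxybenzyl)oxymethyl]benzene-1,2-diol | Oc1cc(COCc2ccc(O)c(O)c2)ccc1O[Si](C(C)C)(C(C)C)C(C)C | intermediate
13 | 3,4,6-tribromo-5-[(2,6-dibromo-3-hydroxy-4-triisopropylsilyloxybenzyl)oxymethyl]benzene-1,2-diol | Oc1c(Br)c(COCc2c(Br)c(O)c(O)c(Br)c2Br)c(Br)cc1O[Si](C(C)C)(C(C)C)C(C)C | intermediate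
14 | 3,4,6-tribromo-5-[(2,6-dibromo-3,4-dihydroxybenzyl)oxymethyl]benzene-1,2-diol | Oc1cc(Br)c(COCc2c(Br)c(O)c(O)c(Br)c2Br)c(Br)c1O | target

Total step count: 8
Longest linear sequence: 6 steps (steps 1, 2, 5, 6, 7, 8)

Steps most likely to fail

Step 7. The still electron-rich catechol ring B may be oxidised to an ortho-quinone that tautomerises to a quinone methide and sheds the benzylic ether. The reagent may also fail to discriminate between the last ring-B position and C5 of ring A, which would leave mixtures of tetra-, penta- and hexabromides. The fallback divides the bromination between a fragment and the ether. It sets out from 7 and 6 and returns at 13. Compound 7 is tribrominated with bromine (3.1 equiv, AcOH, rt), where no benzylic ether is present and HBr is tolerated, to give 3,4,6-tribromo-5-methylbenzene-1,2-diol F1. Acetylation (Ac2O, pyridine) gives 3,4,6-tribromo-5-methyl-1,2-phenylene diacetate F2, and radical bromination of the methyl group (NBS, AIBN, PhCF3, 85 °C) gives 3,4,6-tribromo-5-(bromomethyl)-1,2-phenylene diacetate F3. Silver(I) oxide etherification of F3 with 6 gives 3,4,6-tribromo-5-{[(3-acetoxy-4-triisopropylsilyloxybenzyl)oxy]methyl}-1,2-phenylene diacetate F4. Ammonium acetate in aqueous methanol then gives 3,4,6-tribromo-5-[(3-hydroxy-4-triisopropylsilyloxybenzyl)oxymethyl]benzene-1,2-diol F5. Only two equivalents of NBS (MeCN, –20 → 0 °C), both directed by O3–H of ring A, are then needed to reach 13.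

Step 1. Regiocontrol may be lost through silylation at O3, twofold silylation, or base-induced migration of the silyl group from O4 to the thermodynamically preferred O3 before the acetate is in place. The fallback fixes the regiochemistry with an alkyl group that cannot migrate. It sets out from 1 and returns at 5. Bicarbonate-mediated 4-O-alkylation (4-methoxybenzyl chloride, NaHCO3, NaI, DMF, 40 °C) gives 3-hydroxy-4-(4-methoxybenzyloxy)benzaldehyde F6. Acetylation (Ac2O, pyridine) gives 3-acetoxy-4-(4-methoxybenzyloxy)benzaldehyde F7. Acidolysis with a cation scavenger (TFA, pentamethylbenzene, CH2Cl2, 0 °C) gives 3-acetoxy-4-hydroxybenzaldehyde F8, whose acetate sits on the oxygen it prefers. Fast silylation of the free 4-OH (TIPSOTf, 2,6-lutidine, CH2Cl2, –78 °C) then delivers 5.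

Step 5. The silver-assisted substitution may be sluggish, so that hydrolysis and self-condensation of the bromide to the symmetrical ether outrun the cross-coupling. The fallback reverses the activation to an acid-catalysed imidate alkylation of the 4-methoxybenzyl type. It sets out from 6 and 10 and returns at 11. Bromide 10 is solvolysed (Ag2CO3, acetone/H2O, rt) to 4-(hydroxymethyl)-1,2-phenylene diacetate F9. Alcohol 6 is converted (Cl3CCN, DBU cat., CH2Cl2, 0 °C) into 3-acetoxy-4-triisopropylsilyloxybenzyl 2,2,2-trichloroacetimidate F10. F10 then alkylates F9 under catalytic acid (camphorsulfonic acid, CH2Cl2, 0 °C), the para-silyloxy group stabilising the benzylic cation, to give 11.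

Further compounds
F1 | step 7 | 3,4,6-tribromo-5-methylbenzene-1,2-diol | Cc1c(Br)c(O)c(O)c(Br)c1Br
F2 | step 7 | 3,4,6-tribromo-5-methyl-1,2-phenylene diacetate | Cc1c(Br)c(OC(C)=O)c(OC(C)=O)c(Br)c1Br
F3 | step 7 | 3,4,6-tribromo-5-(bromomethyl)-1,2-phenylene diacetate | BrCc1c(Br)c(OC(C)=O)c(OC(C)=O)c(Br)c1Br
F4 | step 7 | 3,4,6-tribromo-5-{[(3-acetoxy-4-triisopropylsilyloxybenzyl)oxy]methyl}-1,2-phenylene diacetate | CC(=O)Oc1cc(COCc2c(Br)c(OC(C)=O)c(OC(C)=O)c(Br)c2Br)ccc1O[Si](C(C)C)(C(C)C)C(C)C
F5 | step 7 | 3,4,6-tribromo-5-[(3-hydroxy-4-triisopropylsilyloxybenzyl)oxymethyl]benzene-1,2-diol | Oc1cc(COCc2c(Br)c(O)c(O)c(Br)c2Br)ccc1O[Si](C(C)C)(C(C)C)C(C)C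
F6 | step 1 | 3-hydroxy-4-(4-methoxybenzyloxy)benzaldehyde | COc1ccc(COc2ccc(C=O)cc2O)cc1
F7 | step 1 | 3-acetoxy-4-(4-methoxybenzyloxy)benzaldehyde | COc1ccc(COc2ccc(C=O)cc2OC(C)=O)cc1
F8 | step 1 | 3-acetoxy-4-hydroxybenzaldehyde | CC(=O)Oc1cc(C=O)ccc1O
F9 | step 5 | 4-(hydroxymethyl)-1,2-phenylene diacetate | CC(=O)Oc1ccc(CO)cc1OC(C)=O
F10 | step 5 | 3-acetoxy-4-triisopropylsilyloxybenzyl 2,2,2-trichloroacetimidate | CC(=O)Oc1cc(COC(=N)C(Cl)(Cl)Cl)ccc1O[Si](C(C)C)(C(C)C)C(C)C
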